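The readings were computed on assumed constants; scatter was added.

Amounts were what I had: the flask held 17 mM of solid substrate, none of it yet in solution, against 20.4 mM of partner and 0.340 mM of protic impurity.

the same everywhere: partner 20.4 mM
- north-west: solid substrate 17 mM; protic impurity 0.34 mM; temperature 70 °C; the very flask that is asked about, followed so far
- west: solid substrate 8.5 mM; protic impurity 0.34 mM; temperature 65 °C; run made earlier
- flask: solid substrate 17 mM; protic impurity 0.340 mM; temperature 70 °C; time 8.0 d

north-west run (percent of the solid substrate charged)

| time / d | target / % |
|---|---|
| 0.833 | 27.6 |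
| 1.67 | 27.2 |
| 3.00 | 27.3 |
| 4.00 | 27.5 |
| 5.00 | 28.1 |
| 6.00 | 27.1 |

west run (percent of the solid substrate charged)

| time / h | target / % |
|---|---|
| 2.50 | 22.4 |
| 4.00 | 28.0 |
| 6.00 | 30.1 |
| 10.0 | 32.1 |
| 15.0 | 32.2 |
| 20.0 | 33.0 |
| 30.0 | 32.0 |

(scatter of a reading: 0.5 percentage points)

- beta: at 8.0 d raise the temperature by 10 K, then wait 4.0 d
- gamma: change nothing and wait 4.0 d more
- eta: at 8.0 d add partner, 100% of the amount charged, then wait 4.0 d

- what is added takes up no volume worth counting
- at the start none of the solid substrate is in solution
- a reading or a percentage of target counts all its forms, free or not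

- target, in percent of the solid substrate first charged, at 8.0 d
- what to do for the largest gain in target; "none" if nothing gains more than 2 percentage points (beta / gamma / eta / none)
- target present, in percent of the solid substrate first charged, after beta
- target present, in percent of the solid substrate first charged, after gamma

I began with a time. The west run read 22.4% at 2.50 h against a plateau of 32.3%, so its gap closed with a time constant of about 2.12 h. The north-west run was flat at 27.5% from 0.833 d, a wait far longer than that. So I took 27.5% for the flask at 8.0 d and after gamma.

That plateau held 4.67 mM of target, leaving substrate and partner on paper, so I read it as a balance. I counted the impurity as taking its own amount of partner. Target divided by free substrate times free partner, the plateau quotient (an apparent association constant), read 0.0276 mM⁻¹ in the west run and 0.0246 mM⁻¹ in the north-west run.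

The weak link was free substrate, which I had reckoned as everything not in target. I saw two readings of that gap: heat had lowered the quotient, or substrate was missing. Holding the west quotient, the north-west run would be missing 1.33 mM. Under the heat reading, I reckoned beta at 23.8%; under the loss reading, I reckoned it near 27.5%. Neither gains. Under the loss reading, I reckoned eta at 43.9%, a gain of 16 percentage points, so I chose eta.

The forecast gave 27.4% now, 25% after beta, 27.4% after gamma and eta as best, holding that the “plateaus look like a reversible” balance.

The flask gave 27.5% now, 28.0% after beta and 27.5% after gamma, and eta gained 23 points, which is more than my 16 points.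

    solid substrate ⇌ dissolved substrate, rate k1*(cs1 - [dissolved substrate]) while solid is left; crystals form when [dissolved substrate] > cs1 (solubility = 12.0 mM, k = 7.60 h⁻¹)
    dissolved substrate + partner ⇌ target (K = 28.0 M⁻¹, k = 13.0 M⁻¹ h⁻¹, Ea = 88.0 kJ mol⁻¹, ΔH = 3.00 kJ mol⁻¹)
    solid product ⇌ target, rate k3*(cs3 - [target]) while solid is left; crystals form when [target] > cs3 (solubility = 6.10 mM, k = 10.0 h⁻¹)
    2 solid substrate → self-condensation product (k = 22.0 M⁻¹ h⁻¹, Ea = 82.0 kJ mol⁻¹)
    partner + protic impurity → quenched reagent (k = 260 M⁻¹ h⁻¹, Ea = 55.0 kJ mol⁻¹)
    (constants at 70 °C)

The back run from target to dissolved substrate and partner is the main reason target in the flask stopped where it did: with it taken away, target reached 91.5% at 8.0 d. Applied to the 63.8% dissolved substrate and the 75.4% of its charge of partner left free in the flask at 8.0 d, the quotient 0.0276 mM⁻¹ read from the west run gives 27.1% of target. The neighbour flask charged with 42 mM of solid substrate held 28.6% dissolved and 73.6% of its partner free at 8.0 d; the same quotient gives 11.9% there, and that flask stood at 12.0%.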